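**Plan**
- Retrosynthetic cuts, in order: the two ring B acetates and the C5 methyl ether (protecting groups); C4–C4a, the aryl ketone bond of ring C; O1–C2, the benzylic aryl ether; then C8–C1'' (prenyl, traced back to an O-bound 1,1-dimethylallyl group) on ring A and C2–C3 (aroyl–CH2) on the side chain.
- Forward: 3,5-dimethoxyphenol (ring A, bought) gains its prenyl group; 3,4-dihydroxybenzoic acid (ring B, bought) is extended to an (R)-β-hydroxy allyl ester that carries C2, C3 and C4; the halves are joined at O1–C2; ring C is closed last at C4–C4a.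
- Stereochemistry: C2 is the only stereocentre. It is set as the (R)-carbinol by catalyst-controlled transfer hydrogenation, becomes (S) by SN2 inversion in the Mitsunobu etherification, and is a spectator afterwards.
- Feature that allows the ring closure: on ring A, C4a is the only free carbon ortho to O1 (C8 holds the prenyl group), the chain C2–C3–C4 hanging from O1 reaches C4a and no other ring carbon, and C4a lies ortho to the oxygens on C5 and C8a and para to the oxygen on C7.
- The C5 and C7 methyl ethers, equivalent in the symmetric phenol, are told apart only after ring closure, by chelation between the C4 carbonyl and O5.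

Key step: step 10

Remark: the (R,R)-TsDPEN ruthenium catalyst is assumed to reduce the aryl ketone of 12 with the same facial sense as acetophenone, which gives the (R)-carbinol; if the sense were opposite, the (S,S) catalyst would be used.

**Step 1**
Reactants: 1 3,5-dimethoxyphenol; 2 3-chloro-3-methylbut-1-yne
Product: 3 1,3-dimethoxy-5-[(2-methylbut-3-yn-2-yl)oxy]benzene
Conditions: CuCl2·2H2O (1 mol %), DBU, MeCN, 0 °C
Reagents that add atoms: none
Why: Copper-catalysed propargylic substitution of a tertiary propargyl chloride by a phenol is the standard route to aryl 1,1-dimethylpropargyl ethers and should give O- rather than C-alkylation.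

**Step 2**
Reactants: 3 1,3-dimethoxy-5-[(2-methylbut-3-yn-2-yl)oxy]benzene
Product: 4 1,3-dimethoxy-5-[(2-methylbut-3-en-2-yl)oxy]benzene
Conditions: H2 (1 atm), Pd/CaCO3 poisoned with Pb(OAc)2, quinoline, EtOAc, rt
Reagents that add atoms: none
Why: Lindlar-type semihydrogenation of a terminal alkyne should stop at the alkene and leave the aryl ether untouched.

**Step 3**
Reactants: 4 1,3-dimethoxy-5-[(2-methylbut-3-en-2-yl)oxy]benzene
Product: 6 3,5-dimethoxy-2-(3-methylbut-2-en-1-yl)phenol, via Claisen dienone 5 (not isolated)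
Conditions: PhNEt2, 130 °C
Reagents that add atoms: none
Why: The aromatic Claisen rearrangement ([3,3]-sigmatropic shift, then enolisation of dienone 5) delivers the transposed 3-methylbut-2-enyl group to an ortho carbon; the two ortho carbons of 4 are equivalent, so one regioisomer is expected, and the basic solvent should keep the ortho-prenylphenol from closing to a chroman.

**Step 4**
Reactants: 7 3,4-dihydroxybenzoic acid
Product: 8 3,4-diacetoxybenzoic acid
Conditions: Ac2O, pyridine, 0 °C → rt; then H2O
Reagents that add atoms: acetic anhydride, CC(=O)OC(C)=O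
Why: O-Acetylation of both phenols is routine, and the mixed anhydride formed at the carboxyl group should hydrolyse back to the acid on aqueous work-up.

**Step 5**
Reactants: 8 3,4-diacetoxybenzoic acid; 9 2,2-dimethyl-1,3-dioxane-4,6-dione (Meldrum's acid)
Product: 11 5-[(3,4-diacetoxyphenyl)(hydroxy)methylidene]-2,2-dimethyl-1,3-dioxane-4,6-dione, via 3,4-diacetoxybenzoyl chloride 10 (not isolated)
Conditions: (COCl)2, cat. DMF, CH2Cl2, 0 °C → rt, evaporate; then 9, pyridine, CH2Cl2, 0 °C → rt
Reagents that add atoms: none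
Why: C-Acylation of Meldrum's acid by an aroyl chloride (first half of the Oikawa–Yonemitsu β-keto ester synthesis) forms the C2–C3 bond without any strong base that would attack the aryl acetates.

**Step 6**
Reactants: 11 5-[(3,4-diacetoxyphenyl)(hydroxy)methylidene]-2,2-dimethyl-1,3-dioxane-4,6-dione
Product: 12 prop-2-en-1-yl 3-(3,4-diacetoxyphenyl)-3-oxopropanoate
Conditions: allyl alcohol (2 equiv), toluene, 90 °C
Reagents that add atoms: prop-2-en-1-ol (allyl alcohol), C=CCO
Why: Thermal alcoholysis of an acyl Meldrum's acid, with loss of acetone and CO2, should give the β-keto ester under neutral conditions that the aryl acetates tolerate.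

**Step 7**
Reactants: 12 prop-2-en-1-yl 3-(3,4-diacetoxyphenyl)-3-oxopropanoate
Product: 13 prop-2-en-1-yl (3R)-3-(3,4-diacetoxyphenyl)-3-hydroxypropanoate
Conditions: RuCl(p-cymene)[(R,R)-TsDPEN] (1 mol %), HCO2H–Et3N (5:2), EtOAc, 25 °C
Reagents that add atoms: none
Why: Noyori–Ikariya asymmetric transfer hydrogenation of an aryl ketone sets C2 by catalyst control, the (R,R) ligand steering hydride to the face that gives the (R)-carbinol; the allyl C=C, which H2 would reduce, should be inert under transfer conditions.

**Step 8**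
Reactants: 6 3,5-dimethoxy-2-(3-methylbut-2-en-1-yl)phenol; 13 prop-2-en-1-yl (3R)-3-(3,4-diacetoxyphenyl)-3-hydroxypropanoate
Product: 14 prop-2-en-1-yl (3S)-3-(3,4-diacetoxyphenyl)-3-[3,5-dimethoxy-2-(3-methylbut-2-en-1-yl)phenoxy]propanoate
Conditions: PPh3, DIAD, toluene, 0 °C → rt
Reagents that add atoms: none
Why: In the Mitsunobu etherification the phenoxide displaces the oxyphosphonium group by SN2 with inversion, converting (R) into (S); the electron-poor diacetoxyphenyl ring disfavours benzylic ionisation that would erode the configuration.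

**Step 9**
Reactants: 14 prop-2-en-1-yl (3S)-3-(3,4-diacetoxyphenyl)-3-[3,5-dimethoxy-2-(3-methylbut-2-en-1-yl)phenoxy]propanoate
Product: 15 (3S)-3-(3,4-diacetoxyphenyl)-3-[3,5-dimethoxy-2-(3-methylbut-2-en-1-yl)phenoxy]propanoic acid
Conditions: Pd(PPh3)4 (5 mol %), PhSiH3, CH2Cl2, rt
Reagents that add atoms: none
Why: Tsuji–Trost-type deallylation (zerovalent palladium forms the π-allyl complex, hydride from the silane reduces it to propene) frees the acid under neutral conditions, so the aryl acetates survive and the β-aryloxy ester is not exposed to base that could cause E1cB loss of the phenol.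

**Step 10**
Reactants: 15 (3S)-3-(3,4-diacetoxyphenyl)-3-[3,5-dimethoxy-2-(3-methylbut-2-en-1-yl)phenoxy]propanoic acid
Product: 17 (2S)-2-(3,4-diacetoxyphenyl)-5,7-dimethoxy-8-(3-methylbut-2-en-1-yl)chroman-4-one, via acid chloride 16 (not isolated)
Conditions: 1-chloro-N,N,2-trimethylprop-1-en-1-amine, CH2Cl2, 0 °C; then SnCl4, 2,6-di-tert-butyl-4-methylpyridine, CH2Cl2, −78 °C
Reagents that add atoms: none
Why: The α-chloroenamine converts the acid into acid chloride 16 without releasing HCl, and SnCl4 then polarises 16 to an acylium equivalent that attacks C4a; the arenium ion loses its proton to the hindered pyridine and ring A rearomatises. The closest known reaction type is the intramolecular Friedel–Crafts acylation of 3-aryloxypropanoic acids to chroman-4-ones. Ring C closes by 6-exo attack of C4a on the acyl carbon (trig for the tin-bound acid chloride, dig if the free acylium ion is involved), forming C4–C4a. No stereocentre is created, and C2 keeps the configuration given in steps 7 and 8 because none of its bonds takes part. Regioselectivity is fixed by the substrate: the tether reaches only C4a, C8 is blocked by the prenyl group, C6 is out of range, and C4a is activated by the oxygens on C5, C7 and C8a. The chemoselectivity needed, acylation ahead of ionisation of the benzylic C2–O1 bond and of protonation of the prenyl alkene, should be secured by the electron-poor diacetoxyphenyl ring, the low temperature and the proton scavenger.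

**Step 11**
Reactants: 17 (2S)-2-(3,4-diacetoxyphenyl)-5,7-dimethoxy-8-(3-methylbut-2-en-1-yl)chroman-4-one
Product: 18 (2S)-2-(3,4-diacetoxyphenyl)-5-hydroxy-7-methoxy-8-(3-methylbut-2-en-1-yl)chroman-4-one
Conditions: MgI2·OEt2 (3 equiv), toluene–Et2O, 60 °C; cold dilute aq. HCl work-up
Reagents that add atoms: none
Why: In this chelation-controlled ether cleavage, magnesium bound between the C4 carbonyl and O5 activates only the C5 methyl group for SN2 attack by iodide, the C7 ether cannot chelate, and the aprotic reagent should spare the prenyl alkene and C2.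

**Step 12**
Reactants: 18 (2S)-2-(3,4-diacetoxyphenyl)-5-hydroxy-7-methoxy-8-(3-methylbut-2-en-1-yl)chroman-4-one
Product: 19 (2S)-2-(3,4-dihydroxyphenyl)-5-hydroxy-7-methoxy-8-(3-methylbut-2-en-1-yl)chroman-4-one
Conditions: NH4OAc, MeOH–H2O (9:1), rt
Reagents that add atoms: none
Why: Near-neutral transesterification of aryl acetates with NH4OAc in methanol should remove both acetyl groups without generating the phenoxide that would open ring C by retro-oxa-Michael reaction and racemise C2.

**Compound list**
1 | 3,5-dimethoxyphenol | COc1cc(O)cc(OC)c1 | starting material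
2 | 3-chloro-3-methylbut-1-yne | CC(C)(Cl)C#C | starting material
3 | 1,3-dimethoxy-5-[(2-methylbut-3-yn-2-yl)oxy]benzene | COc1cc(OC)cc(OC(C)(C)C#C)c1 | intermediate
4 | 1,3-dimethoxy-5-[(2-methylbut-3-en-2-yl)oxy]benzene | COc1cc(OC)cc(OC(C)(C)C=C)c1 | intermediate
5 | 3,5-dimethoxy-6-(3-methylbut-2-en-1-yl)cyclohexa-2,4-dien-1-one (Claisen dienone, racemic, transient) | O=C1C=C(OC)C=C(OC)C1CC=C(C)C | intermediate
6 | 3,5-dimethoxy-2-(3-methylbut-2-en-1-yl)phenol | COc1cc(O)c(CC=C(C)C)c(OC)c1 | intermediate
7 | 3,4-dihydroxybenzoic acid | OC(=O)c1ccc(O)c(O)c1 | starting material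
8 | 3,4-diacetoxybenzoic acid | CC(=O)Oc1ccc(cc1OC(C)=O)C(O)=O | intermediate
9 | 2,2-dimethyl-1,3-dioxane-4,6-dione (Meldrum's acid) | CC1(C)OC(=O)CC(=O)O1 | starting material
10 | 3,4-diacetoxybenzoyl chloride | CC(=O)Oc1ccc(cc1OC(C)=O)C(Cl)=O | intermediate
11 | 5-[(3,4-diacetoxyphenyl)(hydroxy)methylidene]-2,2-dimethyl-1,3-dioxane-4,6-dione | CC(=O)Oc1ccc(cc1OC(C)=O)C(O)=C1C(=O)OC(C)(C)OC1=O | intermediate
12 | prop-2-en-1-yl 3-(3,4-diacetoxyphenyl)-3-oxopropanoate | C=CCOC(=O)CC(=O)c1ccc(OC(C)=O)c(OC(C)=O)c1 | intermediate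
13 | prop-2-en-1-yl (3R)-3-(3,4-diacetoxyphenyl)-3-hydroxypropanoate | C=CCOC(=O)C[C@@H](O)c1ccc(OC(C)=O)c(OC(C)=O)c1 | intermediate
14 | prop-2-en-1-yl (3S)-3-(3,4-diacetoxyphenyl)-3-[3,5-dimethoxy-2-(3-methylbut-2-en-1-yl)phenoxy]propanoate | C=CCOC(=O)C[C@H](Oc1cc(OC)cc(OC)c1CC=C(C)C)c1ccc(OC(C)=O)c(OC(C)=O)c1 | intermediate
15 | (3S)-3-(3,4-diacetoxyphenyl)-3-[3,5-dimethoxy-2-(3-methylbut-2-en-1-yl)phenoxy]propanoic acid | OC(=O)C[C@H](Oc1cc(OC)cc(OC)c1CC=C(C)C)c1ccc(OC(C)=O)c(OC(C)=O)c1 | intermediate
16 | (3S)-3-(3,4-diacetoxyphenyl)-3-[3,5-dimethoxy-2-(3-methylbut-2-en-1-yl)phenoxy]propanoyl chloride | ClC(=O)C[C@H](Oc1cc(OC)cc(OC)c1CC=C(C)C)c1ccc(OC(C)=O)c(OC(C)=O)c1 | intermediate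
17 | (2S)-2-(3,4-diacetoxyphenyl)-5,7-dimethoxy-8-(3-methylbut-2-en-1-yl)chroman-4-one | COc1cc(OC)c2c(c1CC=C(C)C)O[C@H](c1ccc(OC(C)=O)c(OC(C)=O)c1)CC2=O | intermediate
18 | (2S)-2-(3,4-diacetoxyphenyl)-5-hydroxy-7-methoxy-8-(3-methylbut-2-en-1-yl)chroman-4-one | COc1cc(O)c2c(c1CC=C(C)C)O[C@H](c1ccc(OC(C)=O)c(OC(C)=O)c1)CC2=O | intermediate
19 | (2S)-2-(3,4-dihydroxyphenyl)-5-hydroxy-7-methoxy-8-(3-methylbut-2-en-1-yl)chroman-4-one | COc1cc(O)c2c(c1CC=C(C)C)O[C@H](c1ccc(O)c(O)c1)CC2=O | target

**Step count**
Total: 12 steps. Longest linear sequence: 9 steps (steps 4 to 12, from 3,4-dihydroxybenzoic acid); the ring A branch (steps 1 to 3) joins at step 8.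

**Steps most likely to fail**

Step 10. HCl or the tin halide may add to the trisubstituted prenyl alkene, or the Lewis acid may ionise the C2–O1 bond, before the acylation is complete. The fallback carries a plain allyl group, far less easily protonated, through the acidic steps and builds the prenyl group afterwards. It sets out from 1 and uses 13. Alkylation of 1 with allyl bromide and K2CO3 in acetone should give 1,3-dimethoxy-5-(prop-2-en-1-yloxy)benzene F1. Claisen rearrangement in PhNEt2 at 200 °C should give 2-allyl-3,5-dimethoxyphenol F2. Mitsunobu coupling with 13 (PPh3, DIAD) should give prop-2-en-1-yl (3S)-3-(2-allyl-3,5-dimethoxyphenoxy)-3-(3,4-diacetoxyphenyl)propanoate F3. Deallylation of the ester with Pd(PPh3)4 and PhSiH3 should give (3S)-3-(2-allyl-3,5-dimethoxyphenoxy)-3-(3,4-diacetoxyphenyl)propanoic acid F4. Activation as in step 10 gives (3S)-3-(2-allyl-3,5-dimethoxyphenoxy)-3-(3,4-diacetoxyphenyl)propanoyl chloride F5, not isolated, and SnCl4 at −78 °C should close it to (2S)-8-allyl-2-(3,4-diacetoxyphenyl)-5,7-dimethoxychroman-4-one F6. Olefin cross-metathesis of F6 with 2-methylbut-2-ene and RuCl2(=CHPh)(PCy3)(H2IMes), the second-generation Grubbs catalyst, in CH2Cl2 at 40 °C comes back to the route at 17.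

Step 8. The activated alcohol may dehydrate through the acidic ester α-CH2 to the cinnamate faster than the ortho-substituted phenoxide displaces it; acetyl transfer from the catechol diacetate to the phenoxide and partial benzylic ionisation are further leaks. The fallback replaces the Mitsunobu reaction by SN2 opening of a β-lactone, in which β-elimination from the enolate is geometrically disfavoured. It sets out from 13 and uses 6. Pd(PPh3)4 and PhSiH3 should give (3R)-3-(3,4-diacetoxyphenyl)-3-hydroxypropanoic acid F7. PhSO2Cl in pyridine at 0 °C (carboxyl activation, so retention at the carbinol) should give (4R)-4-(3,4-diacetoxyphenyl)oxetan-2-one F8. The potassium phenoxide of 6 (KOtBu, 1.0 equiv, THF–DMF, −20 → 0 °C) should attack the benzylic C4 of F8 with inversion, as phenoxides do with β-lactones at the alkyl carbon. Acidification comes back to the route at 15, so step 9 is not needed.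

Step 11. The ether cleavage may be too slow at temperatures that ring C tolerates, so that prolonged heating with the Lewis acid opens ring C by retro-oxa-Michael reaction (loss of configuration at C2) or lets iodide attack the acetates. The fallback merges ring closure and ether cleavage in one low-temperature operation. It sets out from 15: acid chloride 16 is made as in step 10 and treated with BCl3 (2.5 equiv) and 2,6-di-tert-butyl-4-methylpyridine in CH2Cl2 from −78 to 0 °C. BCl3 promotes the Friedel–Crafts acylation to 17, which stays boron-bound between the C4 carbonyl and O5 and should lose chloromethane from the C5 ether in the same flask. Hydrolytic work-up comes back to the route at 18.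

**Further compounds**
F1 | step 10 | 1,3-dimethoxy-5-(prop-2-en-1-yloxy)benzene | COc1cc(OC)cc(OCC=C)c1
F2 | step 10 | 2-allyl-3,5-dimethoxyphenol | COc1cc(O)c(CC=C)c(OC)c1
F3 | step 10 | prop-2-en-1-yl (3S)-3-(2-allyl-3,5-dimethoxyphenoxy)-3-(3,4-diacetoxyphenyl)propanoate | C=CCOC(=O)C[C@H](Oc1cc(OC)cc(OC)c1CC=C)c1ccc(OC(C)=O)c(OC(C)=O)c1
F4 | step 10 | (3S)-3-(2-allyl-3,5-dimethoxyphenoxy)-3-(3,4-diacetoxyphenyl)propanoic acid | OC(=O)C[C@H](Oc1cc(OC)cc(OC)c1CC=C)c1ccc(OC(C)=O)c(OC(C)=O)c1
F5 | step 10 | (3S)-3-(2-allyl-3,5-dimethoxyphenoxy)-3-(3,4-diacetoxyphenyl)propanoyl chloride | ClC(=O)C[C@H](Oc1cc(OC)cc(OC)c1CC=C)c1ccc(OC(C)=O)c(OC(C)=O)c1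
F6 | step 10 | (2S)-8-allyl-2-(3,4-diacetoxyphenyl)-5,7-dimethoxychroman-4-one | COc1cc(OC)c2c(c1CC=C)O[C@H](c1ccc(OC(C)=O)c(OC(C)=O)c1)CC2=O
F7 | step 8 | (3R)-3-(3,4-diacetoxyphenyl)-3-hydroxypropanoic acid | OC(=O)C[C@@H](O)c1ccc(OC(C)=O)c(OC(C)=O)c1
F8 | step 8 | (4R)-4-(3,4-diacetoxyphenyl)oxetan-2-one | O=C1C[C@@H](O1)c2ccc(OC(C)=O)c(OC(C)=O)c2
F0 | step 11 | none | none
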